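**Retrosynthetic overview**
1. Target ⇒ ring A opened at C3=C4 (ring-closing metathesis of a C5 acrylate with the prenyl terminus of the C10 chain).
2. Ring B oxepane ⇒ key C5–O bond: palladium-catalysed intramolecular allylic etherification of a Morita–Baylis–Hillman carbonate by the C10 tertiary alcohol.
3. Carbonate ⇒ C5 aldehyde + methyl acrylate; C8 ester ⇒ Mitsunobu inversion with (2S)-2-hydroxy-2-methylbut-3-enoic acid (made from tiglyl alcohol).
4. trans α-Methylene lactone and C7–C8 bond ⇒ CrCl2 allylation of a geraniol-derived β-hydroxy aldehyde (C10 set by Sharpless epoxidation) with an α-(bromomethyl)butenolide made from (5S)-5-(hydroxymethyl)oxolan-2-one.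
5. Ring order: γ-lactone (chiral pool) → ring B (C–O) → ring A (metathesis).

Assumption and convention: (5S)-5-(hydroxymethyl)oxolan-2-one and (2E)-2-methylbut-2-en-1-ol are bought; positions are labelled with germacrane locants (C1–C10 carbocycle, C5–O–C10 ether, C6–O–C12 lactone, C13 exocyclic methylene, C14 methyl on C10, C15 ester carbon on C4).

**Step 1**
Reactants: 1 geraniol
Product: 2 [(2S,3S)-3-methyl-3-(4-methylpent-3-en-1-yl)oxiran-2-yl]methanol
Conditions: Ti(OiPr)4 (5 mol%), L-(+)-diethyl tartrate (6 mol%), t-BuOOH, 4 Å MS, CH2Cl2, −20 °C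
Reagents that add atoms: tert-butyl hydroperoxide, CC(C)(C)OO
Why: Sharpless asymmetric epoxidation of the allylic alcohol; the L-(+)-tartrate catalyst delivers oxygen to the face that gives the (2S,3S)-epoxide, which fixes the future C10 quaternary C–O centre.

**Step 2**
Reactants: 2 [(2S,3S)-3-methyl-3-(4-methylpent-3-en-1-yl)oxiran-2-yl]methanol
Product: 3 (3S)-3,7-dimethyloct-6-ene-1,3-diol
Conditions: NaAlH2(OCH2CH2OMe)2 (Red-Al), THF, 0 °C
Reagents that add atoms: none
Why: Hydroxyl-directed reductive opening of the 2,3-epoxy alcohol, with hydride delivered from the alkoxyaluminate to C2, gives the 1,3-diol and leaves the tertiary C–O bond and its configuration untouched.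

**Step 3**
Reactants: 3 (3S)-3,7-dimethyloct-6-ene-1,3-diol
Product: 4 (3S)-3-hydroxy-3,7-dimethyloct-6-enal
Conditions: TEMPO (10 mol%), PhI(OAc)2 (1.1 equiv), CH2Cl2, 23 °C; used crude
Reagents that add atoms: none
Why: Oxoammonium (TEMPO) oxidation is selective for the primary alcohol, and the tertiary alcohol and trisubstituted alkene do not react.

**Step 4**
Reactants: 5 (5S)-5-(hydroxymethyl)oxolan-2-one
Product: 6 (5S)-5-{[(triethylsilyl)oxy]methyl}oxolan-2-one
Conditions: Et3SiCl, imidazole, CH2Cl2, 0 °C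
Reagents that add atoms: chlorotriethylsilane, CC[Si](Cl)(CC)CC
Why: Standard silylation of the primary alcohol; the triethylsilyl group is chosen because it can later be oxidised off directly to the aldehyde.

**Step 5**
Reactants: 6 (5S)-5-{[(triethylsilyl)oxy]methyl}oxolan-2-one
Product: 8 (5S)-3-methylidene-5-{[(triethylsilyl)oxy]methyl}oxolan-2-one, via sodium formyl enolate 7 (not isolated)
Conditions: NaH, HCO2Et, Et2O, 0 → 23 °C; then (CH2O)n, THF, 65 °C
Reagents that add atoms: formaldehyde (from paraformaldehyde), C=O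
Why: α-Methylenation of the lactone by Claisen formylation, aldol addition to formaldehyde, formyl transfer and E1cB loss of formate; the γ-stereocentre is not involved.

**Step 6**
Reactants: 8 (5S)-3-methylidene-5-{[(triethylsilyl)oxy]methyl}oxolan-2-one
Product: 10 (5S)-3-(bromomethyl)-5-{[(triethylsilyl)oxy]methyl}furan-2(5H)-one, via dibromide 9 (not isolated)
Conditions: Br2, CH2Cl2, −20 °C; then Et3N, 0 °C
Reagents that add atoms: bromine, BrBr
Why: Bromine addition to the exocyclic alkene followed by E2 dehydrobromination toward the ring CH2 gives the conjugated endocyclic butenolide that keeps a primary allylic bromide.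

**Step 7**
Reactants: 4 (3S)-3-hydroxy-3,7-dimethyloct-6-enal; 10 (5S)-3-(bromomethyl)-5-{[(triethylsilyl)oxy]methyl}furan-2(5H)-one
Product: 11 (4R,5S)-4-[(1S,3S)-1,3-dihydroxy-3,7-dimethyloct-6-en-1-yl]-3-methylidene-5-{[(triethylsilyl)oxy]methyl}oxolan-2-one
Conditions: CrCl2 (3 equiv), THF, 0 → 23 °C
Reagents that add atoms: none
Why: Nozaki–Hiyama–Kishi-type allylation in which the allylchromium formed at the exocyclic CH2 adds through the ring γ-carbon (C7) on the face anti to the silyloxymethyl group on C6 (trans lactone, 7R, exocyclic methylene regenerated), and the chair transition state of this E-locked allyl unit gives the anti carbinol (8S), the epimer required for inversion in step 11.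

**Step 8**
Reactants: 12 (2E)-2-methylbut-2-en-1-ol
Product: 13 [(2R,3R)-2,3-dimethyloxiran-2-yl]methanol
Conditions: Ti(OiPr)4 (5 mol%), D-(−)-diethyl tartrate (6 mol%), t-BuOOH, 4 Å MS, CH2Cl2, −20 °C
Reagents that add atoms: tert-butyl hydroperoxide, CC(C)(C)OO
Why: Sharpless asymmetric epoxidation; the D-(−)-tartrate catalyst gives the (2R,3R)-epoxide, which sets the quaternary carbinol of the side-chain acid.

**Step 9**
Reactants: 13 [(2R,3R)-2,3-dimethyloxiran-2-yl]methanol
Product: 16 (2S)-2-methylbut-3-ene-1,2-diol, via hydroxy selenide 14 (not isolated), via selenoxide 15 (not isolated)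
Conditions: PhSeSePh, NaBH4, EtOH, 23 °C; then 30% H2O2, THF, 0 → 23 °C
Reagents that add atoms: none
Why: Sharpless–Lauer epoxide-to-allylic-alcohol conversion, in which selenolate opens the epoxide by SN2 at the less hindered C3 and selenoxide syn-elimination can only go toward the methyl group, so the quaternary C–O bond keeps its configuration (the descriptor changes to S only through priorities).

**Step 10**
Reactants: 16 (2S)-2-methylbut-3-ene-1,2-diol
Product: 17 (2S)-2-hydroxy-2-methylbut-3-enoic acid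
Conditions: TEMPO (7 mol%), NaOCl (2 mol%), NaClO2, MeCN/phosphate buffer pH 6.7, 35 °C
Reagents that add atoms: sodium chlorite, [Na+].[O-]Cl=O
Why: TEMPO/chlorite oxidation takes the primary alcohol through the aldehyde to the acid, while the tertiary allylic alcohol cannot be oxidised.

**Step 11**
Reactants: 11 (4R,5S)-4-[(1S,3S)-1,3-dihydroxy-3,7-dimethyloct-6-en-1-yl]-3-methylidene-5-{[(triethylsilyl)oxy]methyl}oxolan-2-one; 17 (2S)-2-hydroxy-2-methylbut-3-enoic acid
Product: 18 (1R,3S)-3-hydroxy-3,7-dimethyl-1-[(2S,3R)-4-methylidene-5-oxo-2-{[(triethylsilyl)oxy]methyl}oxolan-3-yl]oct-6-en-1-yl (2S)-2-hydroxy-2-methylbut-3-enoate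
Conditions: PPh3, DIAD, toluene, 0 → 23 °C
Reagents that add atoms: none
Why: Mitsunobu esterification, in which the carboxylate displaces the C8 alkoxyphosphonium ion by SN2 with inversion (8S → 8R) while the tertiary hydroxyls are not activated, so the ester and the C8 configuration are installed together.

**Step 12**
Reactants: 18 (1R,3S)-3-hydroxy-3,7-dimethyl-1-[(2S,3R)-4-methylidene-5-oxo-2-{[(triethylsilyl)oxy]methyl}oxolan-3-yl]oct-6-en-1-yl (2S)-2-hydroxy-2-methylbut-3-enoate
Product: 19 (1R,3S)-1-[(2S,3R)-2-formyl-4-methylidene-5-oxooxolan-3-yl]-3-hydroxy-3,7-dimethyloct-6-en-1-yl (2S)-2-hydroxy-2-methylbut-3-enoate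
Conditions: (COCl)2, DMSO, CH2Cl2, −78 → −30 °C; then Et3N, −78 → 0 °C
Reagents that add atoms: none
Why: Under Swern conditions a primary triethylsilyl ether is cleaved by the chlorosulfonium ion and oxidised in the same flask to the aldehyde (oxidative desilylation); no secondary alcohol is present and tertiary alcohols cannot be oxidised.

**Step 13**
Reactants: 19 (1R,3S)-1-[(2S,3R)-2-formyl-4-methylidene-5-oxooxolan-3-yl]-3-hydroxy-3,7-dimethyloct-6-en-1-yl (2S)-2-hydroxy-2-methylbut-3-enoate; 20 methyl acrylate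
Product: 21 methyl 2-[(RS)-hydroxy{(2S,3R)-3-[(1R,3S)-3-hydroxy-1-{[(2S)-2-hydroxy-2-methylbut-3-enoyl]oxy}-3,7-dimethyloct-6-en-1-yl]-4-methylidene-5-oxooxolan-2-yl}methyl]prop-2-enoate
Conditions: DABCO (1 equiv), 20 (10 equiv), THF, 23 °C
Reagents that add atoms: none
Why: Morita–Baylis–Hillman reaction of the activated α-acyloxy aldehyde; the new C5 carbinol forms as an epimer mixture that converges in step 15, and any C6 epimerisation returns the more stable trans lactone.

**Step 14**
Reactants: 21 methyl 2-[(RS)-hydroxy{(2S,3R)-3-[(1R,3S)-3-hydroxy-1-{[(2S)-2-hydroxy-2-methylbut-3-enoyl]oxy}-3,7-dimethyloct-6-en-1-yl]-4-methylidene-5-oxooxolan-2-yl}methyl]prop-2-enoate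
Product: 22 methyl 2-[(RS)-[(tert-butoxycarbonyl)oxy]{(2S,3R)-3-[(1R,3S)-3-hydroxy-1-{[(2S)-2-hydroxy-2-methylbut-3-enoyl]oxy}-3,7-dimethyloct-6-en-1-yl]-4-methylidene-5-oxooxolan-2-yl}methyl]prop-2-enoate
Conditions: Boc2O, DMAP (5 mol%), CH2Cl2, 0 °C
Reagents that add atoms: di-tert-butyl dicarbonate, CC(C)(C)OC(=O)OC(=O)OC(C)(C)C
Why: DMAP-catalysed O-acylation of the only secondary hydroxyl; the two tertiary alcohols are too hindered to react at 0 °C.

**Step 15**
Reactants: 22 methyl 2-[(RS)-[(tert-butoxycarbonyl)oxy]{(2S,3R)-3-[(1R,3S)-3-hydroxy-1-{[(2S)-2-hydroxy-2-methylbut-3-enoyl]oxy}-3,7-dimethyloct-6-en-1-yl]-4-methylidene-5-oxooxolan-2-yl}methyl]prop-2-enoate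
Product: 23 ring B oxepane (5R,6S,7R,8R,10S): C5–O–C10 ether closed; C5 carries the 3-methoxy-3-oxoprop-1-en-2-yl group; C10 carries methyl plus the 4-methylpent-3-enyl chain; trans-fused α-methylene lactone and C8 ester unchanged
Conditions: Pd2(dba)3·CHCl3 (2.5 mol%), DACH-phenyl Trost ligand (7.5 mol%; enantiomer chosen for the 5R configuration), CH2Cl2 (0.005 M), 23 °C
Reagents that add atoms: none
Why: Proposed new method: zerovalent palladium ionises either carbonate epimer to a 2-(methoxycarbonyl)allyl–palladium complex whose faces interconvert by π–σ–π slippage through the unsubstituted CH2 terminus, the tert-butoxide released with CO2 deprotonates the C10 tertiary alcohol, and the alkoxide closes the seven-membered ring at the substituted terminus (seven- rather than nine-membered) from the diastereomeric complex selected by the chiral ligand to give 5R (the matched enantiomer of the ligand is fixed in a first screen, and only the 5R ether can close ring A); the closest known reaction type is the palladium-catalysed dynamic kinetic asymmetric O-allylation of Morita–Baylis–Hillman carbonates with phenols together with intramolecular Tsuji–Trost etherification to five- and six-membered ethers, not yet shown for a tertiary alkoxide closing an oxepane.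

**Step 16**
Reactants: 23 ring B oxepane (5R,6S,7R,8R,10S)
Product: 24 CNP0325750.1: (5R,6S,7R,8R,10S)-5,10-epoxy-15-methoxy-15-oxo-8-{[(2S)-2-hydroxy-2-methylbut-3-enoyl]oxy}germacra-3,11(13)-dien-12,6-olide
Conditions: second-generation Hoveyda–Grubbs catalyst RuCl2(H2IMes)(=CH-C6H4-2-OiPr) (10 mol%), toluene (0.002 M), 80 °C
Reagents that add atoms: none
Why: Ring-closing metathesis, in which the ruthenium alkylidene formed at the prenyl terminus closes onto the 1,1-disubstituted acrylate to give the trisubstituted ring enoate (C2 and C5 cis by ring constraint) with loss of 2-methylpropene, the hindered side-chain vinyl group and the electron-poor lactone methylene being slow partners.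

**Compound list**
1 | geraniol, (2E)-3,7-dimethylocta-2,6-dien-1-ol | CC(C)=CCC/C(C)=C/CO | starting material
2 | [(2S,3S)-3-methyl-3-(4-methylpent-3-en-1-yl)oxiran-2-yl]methanol | OC[C@@H]1O[C@@]1(C)CCC=C(C)C | intermediate
3 | (3S)-3,7-dimethyloct-6-ene-1,3-diol | OCC[C@@](C)(O)CCC=C(C)C | intermediate
4 | (3S)-3-hydroxy-3,7-dimethyloct-6-enal | O=CC[C@@](C)(O)CCC=C(C)C | intermediate
5 | (5S)-5-(hydroxymethyl)oxolan-2-one | OC[C@@H]1CCC(=O)O1 | starting material
6 | (5S)-5-{[(triethylsilyl)oxy]methyl}oxolan-2-one | CC[Si](CC)(CC)OC[C@@H]1CCC(=O)O1 | intermediate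
7 | sodium [(5S)-2-oxo-5-{[(triethylsilyl)oxy]methyl}oxolan-3-ylidene]methanolate | CC[Si](CC)(CC)OC[C@@H]1CC(=C[O-])C(=O)O1.[Na+] | intermediate
8 | (5S)-3-methylidene-5-{[(triethylsilyl)oxy]methyl}oxolan-2-one | CC[Si](CC)(CC)OC[C@@H]1CC(=C)C(=O)O1 | intermediate
9 | (5S)-3-bromo-3-(bromomethyl)-5-{[(triethylsilyl)oxy]methyl}oxolan-2-one (C3 epimers) | CC[Si](CC)(CC)OC[C@@H]1CC(Br)(CBr)C(=O)O1 | intermediate
10 | (5S)-3-(bromomethyl)-5-{[(triethylsilyl)oxy]methyl}furan-2(5H)-one | CC[Si](CC)(CC)OC[C@@H]1C=C(CBr)C(=O)O1 | intermediate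
11 | (4R,5S)-4-[(1S,3S)-1,3-dihydroxy-3,7-dimethyloct-6-en-1-yl]-3-methylidene-5-{[(triethylsilyl)oxy]methyl}oxolan-2-one | C=C1C(=O)O[C@H](CO[Si](CC)(CC)CC)[C@H]1[C@@H](O)C[C@@](C)(O)CCC=C(C)C | intermediate
12 | (2E)-2-methylbut-2-en-1-ol | C/C=C(\C)CO | starting material
13 | [(2R,3R)-2,3-dimethyloxiran-2-yl]methanol | C[C@H]1O[C@]1(C)CO | intermediate
14 | (2R,3S)-2-methyl-3-(phenylselanyl)butane-1,2-diol | C[C@H]([Se]c1ccccc1)[C@](C)(O)CO | intermediate
15 | (2R,3S)-2-methyl-3-(phenylseleninyl)butane-1,2-diol | C[C@H]([Se](=O)c1ccccc1)[C@](C)(O)CO | intermediate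
16 | (2S)-2-methylbut-3-ene-1,2-diol | C=C[C@](C)(O)CO | intermediate
17 | (2S)-2-hydroxy-2-methylbut-3-enoic acid | C=C[C@](C)(O)C(=O)O | intermediate
18 | (1R,3S)-3-hydroxy-3,7-dimethyl-1-[(2S,3R)-4-methylidene-5-oxo-2-{[(triethylsilyl)oxy]methyl}oxolan-3-yl]oct-6-en-1-yl (2S)-2-hydroxy-2-methylbut-3-enoate | C=C1C(=O)O[C@H](CO[Si](CC)(CC)CC)[C@H]1[C@H](OC(=O)[C@@](C)(O)C=C)C[C@@](C)(O)CCC=C(C)C | intermediate
19 | (1R,3S)-1-[(2S,3R)-2-formyl-4-methylidene-5-oxooxolan-3-yl]-3-hydroxy-3,7-dimethyloct-6-en-1-yl (2S)-2-hydroxy-2-methylbut-3-enoate | C=C1C(=O)O[C@H](C=O)[C@H]1[C@H](OC(=O)[C@@](C)(O)C=C)C[C@@](C)(O)CCC=C(C)C | intermediate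
20 | methyl acrylate | C=CC(=O)OC | starting material
21 | methyl 2-[(RS)-hydroxy{(2S,3R)-3-[(1R,3S)-3-hydroxy-1-{[(2S)-2-hydroxy-2-methylbut-3-enoyl]oxy}-3,7-dimethyloct-6-en-1-yl]-4-methylidene-5-oxooxolan-2-yl}methyl]prop-2-enoate | C=C1C(=O)O[C@H](C(O)C(=C)C(=O)OC)[C@H]1[C@H](OC(=O)[C@@](C)(O)C=C)C[C@@](C)(O)CCC=C(C)C | intermediate
22 | methyl 2-[(RS)-[(tert-butoxycarbonyl)oxy]{(2S,3R)-3-[(1R,3S)-3-hydroxy-1-{[(2S)-2-hydroxy-2-methylbut-3-enoyl]oxy}-3,7-dimethyloct-6-en-1-yl]-4-methylidene-5-oxooxolan-2-yl}methyl]prop-2-enoate | C=C1C(=O)O[C@H](C(OC(=O)OC(C)(C)C)C(=C)C(=O)OC)[C@H]1[C@H](OC(=O)[C@@](C)(O)C=C)C[C@@](C)(O)CCC=C(C)C | intermediate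
23 | ring B oxepane (5R,6S,7R,8R,10S): C5–O–C10 ether; C5 bears 3-methoxy-3-oxoprop-1-en-2-yl; C10 bears methyl and 4-methylpent-3-enyl; trans-fused α-methylene lactone; C8 (2S)-2-hydroxy-2-methylbut-3-enoate | C=C[C@](C)(O)C(=O)O[C@@H]1C[C@](C)(CCC=C(C)C)O[C@H](C(=C)C(=O)OC)[C@H]2OC(=O)C(=C)[C@@H]21 | intermediate
24 | CNP0325750.1: (5R,6S,7R,8R,10S)-5,10-epoxy-15-methoxy-15-oxo-8-{[(2S)-2-hydroxy-2-methylbut-3-enoyl]oxy}germacra-3,11(13)-dien-12,6-olide | C=C[C@](C)(O)C(=O)O[C@@H]1C[C@]2(C)CCC=C(C(=O)OC)[C@@H](O2)[C@H]2OC(=O)C(=C)[C@@H]21 | target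

**Step count**
Total: 16 steps (steps 1–3 to aldehyde 4, steps 4–6 to bromide 10, steps 8–10 to acid 17, then steps 7 and 11–16).
Longest linear sequence: 10 steps (1, 2, 3, 7, 11, 12, 13, 14, 15, 16, from geraniol).

**Three steps most likely to fail, with fallbacks**

Step 15 (the proposed palladium etherification). It may give the 5S ether (which cannot close ring A in step 16), the 1,3-diene by β-hydride loss from the allyl complex, or the tert-butyl ether. The fallback uses known chemistry, an intramolecular Nicholas etherification, which is established for cis-2,7-disubstituted oxepanes with hindered alcohols. It sets out from aldehyde 19. Ethynylmagnesium bromide (THF, −78 °C, excess to cover the two hydroxyls) gives propargylic alcohol F1 as C5 epimers. Co2(CO)8 (CH2Cl2, 23 °C) gives hexacarbonyldicobalt complex F2. BF3·OEt2 (CH2Cl2, −20 °C) ionises it to the cobalt-stabilised propargylic cation, which the C10 hydroxyl captures reversibly, so the cis-bridged (5S) cobalt-complexed oxepane F3 accumulates. (NH4)2Ce(NO3)6 (acetone, 0 °C) releases ethynyl oxepane F4. Palladium-catalysed Markovnikov methoxycarbonylation of the terminal alkyne (Pd(OAc)2, 2-pyridyldiphenylphosphine, CH3SO3H, CO, MeOH, 45 °C) then gives 23, where the route is rejoined.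

Step 11 (Mitsunobu inversion). The C8 carbinol is flanked by the branched C7 and a neopentyl-type CH2, and the acid is α-quaternary, so elimination toward C7 or no reaction are possible. The fallback sets out from 11. Dess–Martin periodinane (CH2Cl2, NaHCO3, 0 °C) gives keto lactone F5. Reagent-controlled reduction with (S)-2-methyl-CBS-oxazaborolidine and catecholborane (toluene, −78 °C; the branched C7 side acts as the large group) gives (8R)-alcohol F6 without touching the alkenes. Carbodiimide esterification with 17 (EDC·HCl, DMAP, CH2Cl2; retention at C8) gives 18, where the route is rejoined.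

Step 16 (ring-closing metathesis). Closure of a bridged ring between a trisubstituted prenyl alkene and a 1,1-disubstituted acrylate is slow, and the side-chain vinyl group can sequester the catalyst. The fallback replaces metathesis by an olefination and sets out from 19. Knoevenagel condensation with trimethyl phosphonoacetate (piperidine, AcOH, toluene, 4 Å MS, 60 °C) gives alkylidene phosphonoacetate F7. Selective ozonolysis of the electron-rich trisubstituted alkene (O3, CH2Cl2/pyridine, −78 °C, one equivalent; then Me2S) gives γ-hydroxy aldehyde F8, in equilibrium with its lactol. Cs2CO3 (MeCN, 0.002 M, 23 °C) then triggers reversible oxa-Michael addition of the C10 alkoxide to C5, followed by an irreversible intramolecular Horner–Wadsworth–Emmons olefination of the C4 phosphonate carbanion with the C3 aldehyde. Only the cis-bridged adduct can undergo the olefination, so the sequence converges on 24 directly.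

**Further compounds**
F1 | step 15 | (1R,3S)-3-hydroxy-1-[(2S,3R)-2-[(RS)-1-hydroxyprop-2-yn-1-yl]-4-methylidene-5-oxooxolan-3-yl]-3,7-dimethyloct-6-en-1-yl (2S)-2-hydroxy-2-methylbut-3-enoate | C=C1C(=O)O[C@H](C(O)C#C)[C@H]1[C@H](OC(=O)[C@@](C)(O)C=C)C[C@@](C)(O)CCC=C(C)C
F2 | step 15 | hexacarbonyldicobalt complex of the alkyne of F1 | C=C1C(=O)O[C@H](C(O)C23[Co]4(=C=O)(=C=O)(=C=O)[Co]2(=C=O)(=C=O)(=C=O)C34)[C@H]1[C@H](OC(=O)[C@@](C)(O)C=C)C[C@@](C)(O)CCC=C(C)C
F3 | step 15 | hexacarbonyldicobalt complex of ethynyl oxepane F4 (5R,6S,7R,8R,10S) | C=C[C@](C)(O)C(=O)O[C@@H]1C[C@](C)(CCC=C(C)C)O[C@H](C34[Co]5(=C=O)(=C=O)(=C=O)[Co]3(=C=O)(=C=O)(=C=O)C45)[C@H]2OC(=O)C(=C)[C@@H]21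
F4 | step 15 | ethynyl oxepane: analogue of 23 with ethynyl on C5 in place of the acrylate unit | C=C[C@](C)(O)C(=O)O[C@@H]1C[C@](C)(CCC=C(C)C)O[C@H](C#C)[C@H]2OC(=O)C(=C)[C@@H]21
F5 | step 11 | (4S,5S)-4-[(3S)-3-hydroxy-3,7-dimethyloct-6-enoyl]-3-methylidene-5-{[(triethylsilyl)oxy]methyl}oxolan-2-one | C=C1C(=O)O[C@H](CO[Si](CC)(CC)CC)[C@H]1C(=O)C[C@@](C)(O)CCC=C(C)C
F6 | step 11 | (4R,5S)-4-[(1R,3S)-1,3-dihydroxy-3,7-dimethyloct-6-en-1-yl]-3-methylidene-5-{[(triethylsilyl)oxy]methyl}oxolan-2-one | C=C1C(=O)O[C@H](CO[Si](CC)(CC)CC)[C@H]1[C@H](O)C[C@@](C)(O)CCC=C(C)C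
F7 | step 16 | alkylidene phosphonoacetate: 19 with the formyl group converted to CH=C(CO2Me)P(O)(OMe)2 (E/Z) | C=C1C(=O)O[C@H](C=C(C(=O)OC)P(=O)(OC)OC)[C@H]1[C@H](OC(=O)[C@@](C)(O)C=C)C[C@@](C)(O)CCC=C(C)C
F8 | step 16 | γ-hydroxy aldehyde: F7 with the prenyl terminus cleaved to the C3 aldehyde (open form shown) | C=C1C(=O)O[C@H](C=C(C(=O)OC)P(=O)(OC)OC)[C@H]1[C@H](OC(=O)[C@@](C)(O)C=C)C[C@@](C)(O)CCC=O
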